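**Plan**

- Labels: rings A (cyclobutane), B (nine-membered), C (dihydropyran), D (cyclohexadienone). The terpenoid part uses caryophyllane numbering (C4 bears the ring C oxygen O4, C5 bears the pyran CH2, C7′). Ring D: C1′ (enol ether carbon on O4), C2′ (on C7′), C3′ (C–OH), C4′ (acyl-bearing), C5′ (C=O), C6′ (CMe2).
- Retrosynthesis: ring D is cut at C1′=C2′ and C4′–C5′ in one stroke. This uncovers a 1,3-diketone (C2′ its terminal α-carbon, C4′ its central carbon) and a dimethylmalonyl unit (C1′–C6′–C5′) carried as the ester of the C4 alcohol. Next cuts: the ester C–O bond, then C3′–C4′ (Claisen opening of a temporary δ-lactone), then the lactone O4–C4/C7′–C5 pair (hetero-Diels–Alder on caryophyllene).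
- Forward: rings A and B come with (−)-β-caryophyllene. A temporary δ-lactone fixes C4–O and C5–C (step 1). A ketone enolate opens it to the diketone chain (step 3). The malonyl ester is placed on O4 (step 5). Rings D and C then close in one operation (step 6).
- Stereochemistry: C1 and C9 come from caryophyllene. C4 and C5 come from suprafacial cycloaddition to the E-alkene on its exposed face. The (S)-methine comes from (S)-2-methylbutanoic acid. The key step creates no stereocentre.
- Enabling feature: ring D is a cyclic β-triketone. C2′ and C4′ are the two nucleophilic carbons of one 1,3-diketone, C1′ and C5′ are the carbonyl carbons flanking CMe2, and the ring C oxygen sits on C1′. The malonyl unit can therefore be delivered from O4 through a six-membered transition state.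

Key step: step 6

Assumption: the enolised β-triketone of ring D interconverts freely between tautomers and is written in the tautomer of the target; acids 7 and 10 are taken as commercial.

**Step 1**
Reactants: 1 (−)-β-caryophyllene; 2 Meldrum's acid; 3 formaldehyde
Product: 6 caryophyllane-fused δ-lactone, via 5-methylidene Meldrum's acid 4 (not isolated), via dioxinone cycloadduct 5 (not isolated)
Conditions: 2 (added slowly), aq. CH2O, ethylenediammonium diacetate (cat.), CH3CN, 23 → 45 °C; then H2O–pyridine, 95 °C
Reagents that add atoms: water, O
Why: Domino Knoevenagel condensation/inverse-electron-demand hetero-Diels–Alder reaction: heterodiene 4 should add across the strained E-configured C4=C5 bond rather than the exocyclic alkene, with O to the more substituted C4 and CH2 to C5; the suprafacial addition on the exposed face of the alkene (the face that peracids epoxidise) sets C4 and C5 and the trans ring fusion, and hydrolysis of the ketene acetal with decarboxylation then gives the lactone.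

**Step 2**
Reactants: 7 (S)-2-methylbutanoic acid
Product: 8 (S)-3-methylpentan-2-one
Conditions: CH3Li (2.1 equiv), Et2O, 0 °C; inverse quench into cold 1 M HCl
Reagents that add atoms: methyllithium, [Li]C
Why: Ketone synthesis from a carboxylic acid and an organolithium: CH3Li adds to the lithium carboxylate to give a stable dilithium gem-diolate that releases the ketone only on acidic quench, so over-addition and enolisation of the α-stereocentre should be avoided.

**Step 3**
Reactants: 6 caryophyllane-fused δ-lactone; 8 (S)-3-methylpentan-2-one
Product: 9 hydroxy diketone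
Conditions: 8 (2.2 equiv), LiN(iPr)2 (2.2 equiv), THF, −78 °C; then 6, −78 → −20 °C; AcOH quench
Reagents that add atoms: none
Why: Crossed Claisen condensation: the kinetic methyl-side lithium enolate of 8 adds to the unhindered lactone carbonyl, the ring opens and the β-diketone is held as its lithium enolate, which blocks the reverse reaction; the (S)-methine is not deprotonated under these kinetic conditions and no stereocentre is formed.

**Step 4**
Reactants: 10 3-methoxy-2,2-dimethyl-3-oxopropanoic acid
Product: 11 methyl 3-chloro-2,2-dimethyl-3-oxopropanoate
Conditions: (COCl)2 (1.2 equiv), DMF (cat.), CH2Cl2, 0 → 23 °C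
Reagents that add atoms: oxalyl chloride, O=C(Cl)C(=O)Cl
Why: Acid chloride formation through the Vilsmeier-type chloroiminium species; the acid has no α-hydrogen, so no ketene can form.

**Step 5**
Reactants: 9 hydroxy diketone; 11 methyl 3-chloro-2,2-dimethyl-3-oxopropanoate
Product: 12 tethered malonate diketone
Conditions: LiN(SiMe3)2 (2.1 equiv), THF, −78 → 0 °C; 11 (1.3 equiv), 0 → 23 °C; AcOH quench
Reagents that add atoms: none
Why: O-Acylation of a lithium alkoxide by an acid chloride: in the dianion of 9 the tertiary alkoxide is the more basic and more nucleophilic site compared with the chelated lithium diketonate, and 11 cannot form a ketene, so the hindered ester should form without touching any stereocentre.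

**Step 6**
Reactants: 12 tethered malonate diketone
Product: 15 target meroterpenoid, via triketo ester 13 (not isolated), via hydroxy acyltrione 14 (not isolated)
Conditions: LiN(iPr)2 (2.3 equiv), THF (0.02 M), −78 → 45 °C; 1 M HCl to pH 3, extraction into PhMe; pyridinium p-toluenesulfonate (cat.), 4 Å molecular sieves, 60 °C
Reagents that add atoms: none
Why: Proposed new method: LiN(iPr)2 should convert the 1,3-diketone into its dianion, whose terminal carbanion C2′ adds to the tethered ester carbonyl C1′ through a six-membered transition state; the cyclic tetrahedral adduct collapses by O→C acyl transfer to triketo ester 13, the doubly activated C4′ then attacks the methyl ester C5′ (Dieckmann condensation) to give acyltrione 14, and on acidification the C4 hydroxyl adds back to the C1′ carbonyl and water is lost. The closest known reaction types are the Baker–Venkataraman acyl transfer followed by cyclodehydration to chromones, the γ-acylation of β-diketone dianions by esters and the Claisen cyclisation of triketo esters to acylphloroglucinol-type triones; they have not been combined as one tandem on a tert-alkyl malonate, hence the label. Ring D closes 6-exo-trig at C4′–C5′ after the 6-exo-trig delivery of C1′ to C2′, and ring C closes 6-exo-trig by hemiketalisation of O4 at C1′ followed by dehydration to the C1′=C2′ enol ether. No stereocentre is formed: C1, C4, C5 and C9 are not involved, and the (S)-methine should survive because the second deprotonation takes place at the CH2 group C2′ and not at the more hindered methine. The step needs C- and not O-acylation and ether closure at C1′ and not at C3′: the tether delivers the acyl group to C2′ only, the C-acylated trione enolate is the thermodynamic sink for any enol lactone, and C1′ is the one ring carbonyl that is not locked in the hydrogen-bonded chelate with the 2-methylbutanoyl group, while the weak acid avoids ionisation of the tertiary alcohol.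

**Compound list**

1 | (−)-β-caryophyllene, (1R,4E,9S)-4,11,11-trimethyl-8-methylidenebicyclo[7.2.0]undec-4-ene | C/C1=C\CCC(=C)[C@H]2CC([C@@H]2CC1)(C)C | starting material
2 | Meldrum's acid, 2,2-dimethyl-1,3-dioxane-4,6-dione | CC1(C)OC(=O)CC(=O)O1 | starting material
3 | formaldehyde (aqueous solution) | C=O | starting material
4 | 5-methylidene Meldrum's acid, 2,2-dimethyl-5-methylidene-1,3-dioxane-4,6-dione | C=C1C(=O)OC(C)(C)OC1=O | intermediate
5 | dioxinone cycloadduct: 2,2-dimethyl-1,3-dioxin-4-one fused to a dihydropyran that is trans-fused to ring B, O on C4 (4R), CH2 on C5 (5S), 1R,9S | C=C1CC[C@H]2CC3=C(O[C@]2(C)CC[C@@H]2[C@@H]1CC2(C)C)OC(C)(C)OC3=O | intermediate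
6 | caryophyllane-fused δ-lactone: 4-lactone of 3-[(1R,4R,5S,9S)-4-hydroxy-4,11,11-trimethyl-8-methylidenebicyclo[7.2.0]undecan-5-yl]propanoic acid | C=C1CC[C@H]2CCC(=O)O[C@]2(C)CC[C@@H]2[C@@H]1CC2(C)C | intermediate
7 | (S)-2-methylbutanoic acid | CC[C@H](C)C(=O)O | starting material
8 | (S)-3-methylpentan-2-one | CC[C@H](C)C(C)=O | intermediate
9 | hydroxy diketone: (6S)-1-[(1R,4R,5S,9S)-4-hydroxy-4,11,11-trimethyl-8-methylidenebicyclo[7.2.0]undecan-5-yl]-6-methyloctane-3,5-dione | C=C1CC[C@@H](CCC(=O)CC(=O)[C@@H](C)CC)[C@@](O)(C)CC[C@@H]2[C@@H]1CC2(C)C | intermediate
10 | 3-methoxy-2,2-dimethyl-3-oxopropanoic acid (monomethyl 2,2-dimethylmalonate) | COC(=O)C(C)(C)C(=O)O | starting material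
11 | methyl 3-chloro-2,2-dimethyl-3-oxopropanoate | COC(=O)C(C)(C)C(=O)Cl | intermediate
12 | tethered malonate diketone: methyl (1R,4R,5S,9S)-4,11,11-trimethyl-8-methylidene-5-[(6S)-6-methyl-3,5-dioxooctyl]bicyclo[7.2.0]undecan-4-yl 2,2-dimethylpropanedioate | C=C1CC[C@@H](CCC(=O)CC(=O)[C@@H](C)CC)[C@@](OC(=O)C(C)(C)C(=O)OC)(C)CC[C@@H]2[C@@H]1CC2(C)C | intermediate
13 | triketo ester: methyl (8S)-4-{[(1R,4R,5S,9S)-4-hydroxy-4,11,11-trimethyl-8-methylidenebicyclo[7.2.0]undecan-5-yl]methyl}-2,2,8-trimethyl-3,5,7-trioxodecanoate (C4 of the chain enolisable, not defined) | C=C1CC[C@@H](CC(C(=O)C(C)(C)C(=O)OC)C(=O)CC(=O)[C@@H](C)CC)[C@@](O)(C)CC[C@@H]2[C@@H]1CC2(C)C | intermediate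
14 | hydroxy acyltrione: 3,5-dihydroxy-6,6-dimethyl-4-[(2S)-2-methylbutanoyl]-2-{[(1R,4R,5S,9S)-4-hydroxy-4,11,11-trimethyl-8-methylidenebicyclo[7.2.0]undecan-5-yl]methyl}cyclohexa-2,4-dien-1-one (one enol tautomer) | C=C1CC[C@@H](CC3=C(O)C(C(=O)[C@@H](C)CC)=C(O)C(C)(C)C3=O)[C@@](O)(C)CC[C@@H]2[C@@H]1CC2(C)C | intermediate
15 | target: ring C dihydropyran trans-fused to ring B with O on C4 (4R) and C7′ on C5 (5S), 1R,9S; ring D with C1′=C2′ enol ether, C3′–OH, C4′-[(2S)-2-methylbutanoyl], C5′=O, C6′ dimethyl; C8 exocyclic methylidene | C=C1CC[C@H]2CC3=C(O[C@]2(C)CC[C@@H]2[C@@H]1CC2(C)C)C(C)(C)C(=O)C(C(=O)[C@@H](C)CC)=C3O | target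

**Totals**

Total step count: 6. Longest linear sequence: 4 steps (1, 3, 5, 6) from (−)-β-caryophyllene.

**Steps most likely to fail**

1. Step 6 (proposed new method). What may go wrong:
   - the hindered tert-alkyl ester carbonyl may resist attack by the terminal carbanion;
   - O-acylation to an enol lactone may stall the Dieckmann closure;
   - deprotonation at the methine may erode the (S)-configuration;
   - the ether may close at C3′ instead of C1′, or the tertiary alcohol may ionise in the acid stage.

   Fallback by known chemistry, setting out from 7 and 1 and returning at 15: ring D is made separately and joined to caryophyllene by the hetero-Diels–Alder reaction typical of this compound class. Acid 7 is converted with oxalyl chloride into (S)-2-methylbutanoyl chloride F1. Friedel–Crafts acylation of phloroglucinol with F1 (AlCl3) gives (2S)-2-methyl-1-(2,4,6-trihydroxyphenyl)butan-1-one F2. Twofold C-methylation (CH3I, NaOCH3, CH3OH) gives 2-[(2S)-2-methylbutanoyl]-4,4-dimethylcyclohexane-1,3,5-trione F3. Knoevenagel condensation of F3 with formaldehyde 3 in the presence of 1 generates the methylidene trione, which adds across C4=C5 to give 15 after separation from regio- and diastereomers.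

2. Step 5. What may go wrong: the acylation of the hindered tertiary alkoxide by the α,α-disubstituted acid chloride may be slow, and the diketonate oxygen may be acylated in competition.

   Fallback, setting out from 9 and returning at 13: the tether is omitted. Hydroxy diketone 9 is converted with LiN(iPr)2 (3.2 equiv) into its alkoxide/diketone dianion. The terminal carbanion is acylated by dimethyl 2,2-dimethylmalonate (γ-acylation of a β-diketone dianion by an ester), which gives triketo ester 13 as its polyanion. The warming and acid stages of step 6 then lead on through 14 to 15.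

3. Step 1. What may go wrong:
   - the heterodiene may be intercepted by a second molecule of 2;
   - ene reaction or attack at the exocyclic alkene may compete with the cycloaddition;
   - facial selectivity on the endocyclic alkene may be poor.

   Fallback, setting out from 1 and returning at 6: the heterodiene is changed to one at the aldehyde oxidation level, with no decarboxylation. Caryophyllene 1 is heated with acrolein (hydroquinone, sealed tube) in a thermal inverse-demand hetero-Diels–Alder reaction to give the ring B-fused 3,4-dihydro-2H-pyran F4. The cyclic enol ether is then oxidised to lactone 6 with pyridinium chlorochromate (C5H5NH[CrO3Cl]).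

**Further compounds**

F1 | step 6 | (S)-2-methylbutanoyl chloride | CC[C@H](C)C(=O)Cl
F2 | step 6 | (2S)-2-methyl-1-(2,4,6-trihydroxyphenyl)butan-1-one | CC[C@H](C)C(=O)c1c(O)cc(O)cc1O
F3 | step 6 | 2-[(2S)-2-methylbutanoyl]-4,4-dimethylcyclohexane-1,3,5-trione (enol form) | CC[C@H](C)C(=O)C1=C(O)CC(=O)C(C)(C)C1=O
F0 | step 5 | none | none
F4 | step 1 | ring B-fused 3,4-dihydro-2H-pyran from acrolein, O on C4 (4R), CH2 on C5 (5S), 1R,9S | C=C1CC[C@H]2CC=CO[C@]2(C)CC[C@@H]2[C@@H]1CC2(C)C
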